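Start from a one-step world: let the coupling partner add to the starting material and do nothing else, and target tops out at 80.0% of the solid substrate charged. That is the first ceiling.

solid substrate 2.2 M; coupling partner 0.800 equiv; protic impurity 0.440 M; time 4.0 d

* why nothing more happens at 4.0 d, or that something still does (for what has run out or reacted, a solid counts together with what of it has only dissolved) (forward and back rates have come level / all of the solid substrate has reacted / the coupling partner has run out first / it is still moving)
* amount of target at 4.0 d, in percent of the solid substrate charged
* amount of starting material at 4.0 d, in percent of the solid substrate charged
* amount of target if the flask were left three thousand times as long, in percent of the solid substrate charged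

- solid substrate is a solid; its amount is given per volume of the solution
- at the start none of the solid substrate is in solution
- what has only dissolved of solid substrate counts as not reacted
- the reaction counts as stopped when no species that holds the solid substrate changes by six tenths of a point or more over the second half of the time
- starting material means what is dissolved; the solid is not counted in it
- run time (flask): 4.0 d

    starting material + coupling partner ⇌ isomer of the product (K1 = 1.2 L mol⁻¹, k1 = 0.024 L mol⁻¹ min⁻¹)
    coupling partner + protic impurity → quenched reagent (k2 = 0.0095 L mol⁻¹ min⁻¹)
    starting material + coupling partner ⇌ target (K3 = 0.67 L mol⁻¹, k3 = 0.046 L mol⁻¹ min⁻¹)
    solid substrate ⇌ starting material, rate k4*(cs4 - [starting material]) while solid is left; crystals form when [starting material] > cs4 (cs4 = 0.77 M, k4 = 0.0066 min⁻¹)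

Lower the ceiling. Hold [starting material] at its solubility, 0.77 M, while solid remains; the dissolution half-life, 1.75 h, is short against 4.0 d. Let both additions reach balance (thermodynamic control): their forward half-lives, 0.14 h and 0.27 h, are short against 4.0 d. Free partner, target and isomer then stand in fixed proportion. 21.1% of the partner pool ends as target: call this the capture share.

Suppose the protic impurity takes nothing. The pool is the whole charge, and target stays below 16.9%. That is the tight ceiling.

Now suppose the impurity takes its full 0.440 M, one partner each. The pool falls to 1.32 M, and the floor is 12.7%.

Find the edge that holds. At balance, free partner stands at no less than 0.541 M while impurity lasts. So the impurity's half-life is at most 0.0937 d, short against 4.0 d. Commit to the floor. Check the solid: the dissolved total of 1.55 M is less than the 2.2 M charged, so solid stays and starting material stands at 35.0%. Expect the same target after the long wait.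

The forecast sits on the same floor: forward and back rates have come level, target 12.69%, starting material 35%, and 12.69% after the long wait. Its ground for the last: “The system is at equilibrium, so waiting longer changes nothing”.

In the flask, forward and back rates have come level: target stands at 12.7% and starting material at 35.0%, with target at 12.7% after the long wait.

In this flask, protic impurity stands at 0% of its charge at 4.00 d. Take the capture share to the neighbour flask with 0.320 equiv of coupling partner. Its pool is 0.264 M, and 21.1% of that gives 2.53% of the solid substrate charged. In that neighbour flask, target stands at 2.54%.

The rate constants were chosen freely; the rest is arithmetic.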